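A direct plan would condense 3-prenylphloroacetophenone bis-allyl ether A1 with 4-hydroxy-3,5-diprenylbenzaldehyde A2 to chalcone A3, close A3 through its one free ortho hydroxyl to flavanone A4, dehydrogenate A4 to flavone A5 and remove the allyl groups. Its weakest steps would be:
- the aldol (Claisen–Schmidt) condensation, because aldehyde A2 would be deactivated by its para phenolate and the enolate of ketone A1 would be flanked by two ortho substituents;
- the ring closure at oxygen, because the 8- versus 6-prenyl outcome would depend only on which hydroxyl is masked at that moment;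
- the dehydrogenation of A4, because the usual oxidants (iodine, quinones, selenium dioxide, divalent palladium salts) would also attack prenyl groups that stand beside phenols.

The route would rest on closing ring C at the C4–C4a carbon–carbon bond, not at oxygen. O1–C2 would be made first, by adding the single free hydroxyl of a 2-prenylphloroglucinol diallyl ether to a ring B arylpropiolate; the derived (Z)-3-aryloxy-3-arylacrylic acid would then acylate ring A intramolecularly. The step exploits one feature of ring A: of the two carbons ortho to O1, C8 already carries the prenyl group, so only C4a can be attacked and the 8-prenyl pattern is fixed by connectivity. C2=C3 comes from an alkyne at the flavone oxidation level, so no aldol condensation, no choice between two ring A oxygens and no dehydrogenation would be needed.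

Key step: step 8

Assumption: adduct 11 and acid 12 are drawn and named as the Z isomers expected from anti addition; any E isomer formed alongside would be carried through, because both geometries should converge under the conditions of step 8.

Step 1
Reactants: 1 phloroglucinol (benzene-1,3,5-triol); 2 allyl bromide (3-bromoprop-1-ene)
Product: 3 3,5-bis(prop-2-en-1-yloxy)phenol
Conditions: 2 (2.0 equiv), K2CO3 (2.2 equiv), DMF, 0 °C to rt; chromatography
Reagents that add atoms: allyl bromide (2), C=CCBr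
Why: Williamson ether synthesis under statistical control, in which the phenoxides should be alkylated at oxygen in DMF and the symmetric diether should be separable from the mono- and triethers, leaving exactly one free hydroxyl, the future O1.

Step 2
Reactants: 3 3,5-bis(prop-2-en-1-yloxy)phenol; 4 prenyl bromide (1-bromo-3-methylbut-2-ene)
Product: 5 2-(3-methylbut-2-en-1-yl)-3,5-bis(prop-2-en-1-yloxy)phenol
Conditions: NaH (1.05 equiv), toluene, 0 °C; 4 (0.95 equiv), rt
Reagents that add atoms: prenyl bromide (4), CC(C)=CCBr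
Why: Ortho-C-alkylation of a sodium phenoxide in a non-polar solvent, in which the tight sodium–oxygen ion pair should deliver the allylic bromide to a carbon next to the only free hydroxyl (the two ortho carbons are equivalent), so that the prenyl group ends up beside the future O1, while a slight deficit of bromide limits double alkylation.

Step 3
Reactants: 6 4-iodophenol; 4 prenyl bromide (1-bromo-3-methylbut-2-ene)
Product: 7 4-iodo-2,6-bis(3-methylbut-2-en-1-yl)phenol
Conditions: NaH (2.2 equiv), 4 (2.2 equiv), toluene, 0 °C to rt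
Reagents that add atoms: prenyl bromide (4), CC(C)=CCBr
Why: Twofold ortho-C-alkylation of a sodium phenoxide in toluene, in which the para position is blocked by iodine so that both ortho carbons should take up a prenyl group in turn, the aryl iodide being inert to NaH and to the bromide.

Step 4
Reactants: 7 4-iodo-2,6-bis(3-methylbut-2-en-1-yl)phenol; 2 allyl bromide (3-bromoprop-1-ene)
Product: 8 5-iodo-1,3-bis(3-methylbut-2-en-1-yl)-2-(prop-2-en-1-yloxy)benzene
Conditions: 2 (1.5 equiv), K2CO3 (2 equiv), DMF, 50 °C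
Reagents that add atoms: allyl bromide (2), C=CCBr
Why: Williamson ether synthesis that caps the hindered phenol so that it can neither add to the ynoate in step 6 nor be acylated in step 8, with the same group as on ring A so that one reagent removes all three at the end.

Step 5
Reactants: 8 5-iodo-1,3-bis(3-methylbut-2-en-1-yl)-2-(prop-2-en-1-yloxy)benzene; 9 methyl propiolate (methyl prop-2-ynoate)
Product: 10 methyl 3-[3,5-bis(3-methylbut-2-en-1-yl)-4-(prop-2-en-1-yloxy)phenyl]prop-2-ynoate
Conditions: 9 (3 equiv), PdCl2(PPh3)2 (3 mol %), CuI (6 mol %), K2CO3 (2 equiv), THF, 65 °C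
Reagents that add atoms: methyl propiolate (9), C#CC(=O)OC
Why: Sonogashira coupling of an aryl iodide with an alkyl propiolate under amine-free carbonate conditions, which avoids conjugate addition of an amine to the propiolate, while the aryl allyl ether should not be ionised by zerovalent palladium in the absence of an allyl acceptor and the prenyl groups are inert.

Step 6
Reactants: 5 2-(3-methylbut-2-en-1-yl)-3,5-bis(prop-2-en-1-yloxy)phenol; 10 methyl 3-[3,5-bis(3-methylbut-2-en-1-yl)-4-(prop-2-en-1-yloxy)phenyl]prop-2-ynoate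
Product: 11 methyl (2Z)-3-[3,5-bis(3-methylbut-2-en-1-yl)-4-(prop-2-en-1-yloxy)phenyl]-3-[2-(3-methylbut-2-en-1-yl)-3,5-bis(prop-2-en-1-yloxy)phenoxy]prop-2-enoate
Conditions: Cs2CO3 (0.5 equiv), DMF, 70 °C
Reagents that add atoms: none
Why: Base-catalysed oxa-Michael addition of a phenol to a 3-arylpropiolate, which forms the O1–C2 bond through the only free hydroxyl of 5 and, by anti protonation of the allenolate, should give mainly the Z isomer with the aryloxy group and the ester on the same side, as the ring closure requires.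

Step 7
Reactants: 11 methyl (2Z)-3-[3,5-bis(3-methylbut-2-en-1-yl)-4-(prop-2-en-1-yloxy)phenyl]-3-[2-(3-methylbut-2-en-1-yl)-3,5-bis(prop-2-en-1-yloxy)phenoxy]prop-2-enoate
Product: 12 (2Z)-3-[3,5-bis(3-methylbut-2-en-1-yl)-4-(prop-2-en-1-yloxy)phenyl]-3-[2-(3-methylbut-2-en-1-yl)-3,5-bis(prop-2-en-1-yloxy)phenoxy]prop-2-enoic acid
Conditions: LiOH·H2O (3 equiv), THF–H2O (3:1), 40 °C; then 1 M HCl to pH 3, 0 °C
Reagents that add atoms: lithium hydroxide, [Li+].[OH-]
Why: Saponification of the methyl ester by acyl–oxygen cleavage, to which the aryl vinyl ether, the allyl ethers and the prenyl groups should be stable, and the cold dilute acid of the work-up meets no free phenol beside a prenyl group.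

Step 8
Reactants: 12 (2Z)-3-[3,5-bis(3-methylbut-2-en-1-yl)-4-(prop-2-en-1-yloxy)phenyl]-3-[2-(3-methylbut-2-en-1-yl)-3,5-bis(prop-2-en-1-yloxy)phenoxy]prop-2-enoic acid
Product: 14 2-[3,5-bis(3-methylbut-2-en-1-yl)-4-(prop-2-en-1-yloxy)phenyl]-8-(3-methylbut-2-en-1-yl)-5,7-bis(prop-2-en-1-yloxy)-4H-chromen-4-one, via mixed trifluoroacetic anhydride 13 (not isolated)
Conditions: (CF3CO)2O (1.1 equiv), CH2Cl2, −20 to 0 °C
Reagents that add atoms: none
Why: Intramolecular Friedel–Crafts acylation of a 3-aryloxy-3-arylacrylic acid, the long-known carbon–carbon ring closure of such acids to flavones, run here through the mixed trifluoroacetic anhydride 13 so that no mineral or Lewis acid is present. Ionisation of 13 gives an acylium ion that is at the same time an aryloxycarbenium-substituted ketene, which lowers the C2–C3 bond order and lets any E isomer reach the reactive Z geometry. Ring C closes by attack of ring A carbon C4a on the acyl carbon (6-exo with respect to the C=O bond, equivalently a 6π-electrocyclisation of the ketene form), and loss of the proton restores ring A and gives the 4-pyranone. The step needs regioselectivity among the positions of ring A: acylation can only occur ortho to O1, one of the two ortho carbons (C8) carries the prenyl group, and the free one is also ortho and para to the two allyloxy groups, so the 8-prenyl flavone is the only possible regioisomer. Closure onto ring B to an indenone would require a five-membered transition state at a carbon meta to its oxygen and should not compete. No stereocentre is formed; the aryl allyl ethers are stable to trifluoroacetic acid, no phenol is free beside a prenyl group, and one equivalent of anhydride at low temperature should keep protonation of the prenyl double bonds and ring trifluoroacetylation slow relative to ring closure.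

Step 9
Reactants: 14 2-[3,5-bis(3-methylbut-2-en-1-yl)-4-(prop-2-en-1-yloxy)phenyl]-8-(3-methylbut-2-en-1-yl)-5,7-bis(prop-2-en-1-yloxy)-4H-chromen-4-one
Product: 15 epimedonin L, 5,7-dihydroxy-2-[4-hydroxy-3,5-bis(3-methylbut-2-en-1-yl)phenyl]-8-(3-methylbut-2-en-1-yl)-4H-chromen-4-one
Conditions: Pd(PPh3)4 (5 mol %), morpholine (10 equiv), THF, rt
Reagents that add atoms: none
Why: Tsuji–Trost deallylation, in which zerovalent palladium ionises the three aryl allyl ethers to π-allyl complexes that morpholine traps, which should free the three phenols under neutral conditions that leave the prenyl groups and the 4-pyranone untouched.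

## Compound list
1 | phloroglucinol (benzene-1,3,5-triol) | Oc1cc(O)cc(O)c1 | starting material
2 | allyl bromide (3-bromoprop-1-ene) | C=CCBr | starting material
3 | 3,5-bis(prop-2-en-1-yloxy)phenol | Oc1cc(OCC=C)cc(OCC=C)c1 | intermediate
4 | prenyl bromide (1-bromo-3-methylbut-2-ene) | CC(C)=CCBr | starting material
5 | 2-(3-methylbut-2-en-1-yl)-3,5-bis(prop-2-en-1-yloxy)phenol | Oc1cc(OCC=C)cc(OCC=C)c1CC=C(C)C | intermediate
6 | 4-iodophenol | Oc1ccc(I)cc1 | starting material
7 | 4-iodo-2,6-bis(3-methylbut-2-en-1-yl)phenol | CC(C)=CCc1cc(I)cc(CC=C(C)C)c1O | intermediate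
8 | 5-iodo-1,3-bis(3-methylbut-2-en-1-yl)-2-(prop-2-en-1-yloxy)benzene | CC(C)=CCc1cc(I)cc(CC=C(C)C)c1OCC=C | intermediate
9 | methyl propiolate (methyl prop-2-ynoate) | C#CC(=O)OC | starting material
10 | methyl 3-[3,5-bis(3-methylbut-2-en-1-yl)-4-(prop-2-en-1-yloxy)phenyl]prop-2-ynoate | COC(=O)C#Cc1cc(CC=C(C)C)c(OCC=C)c(CC=C(C)C)c1 | intermediate
11 | methyl (2Z)-3-[3,5-bis(3-methylbut-2-en-1-yl)-4-(prop-2-en-1-yloxy)phenyl]-3-[2-(3-methylbut-2-en-1-yl)-3,5-bis(prop-2-en-1-yloxy)phenoxy]prop-2-enoate | COC(=O)/C=C(\Oc1cc(OCC=C)cc(OCC=C)c1CC=C(C)C)c1cc(CC=C(C)C)c(OCC=C)c(CC=C(C)C)c1 | intermediate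
12 | (2Z)-3-[3,5-bis(3-methylbut-2-en-1-yl)-4-(prop-2-en-1-yloxy)phenyl]-3-[2-(3-methylbut-2-en-1-yl)-3,5-bis(prop-2-en-1-yloxy)phenoxy]prop-2-enoic acid | OC(=O)/C=C(\Oc1cc(OCC=C)cc(OCC=C)c1CC=C(C)C)c1cc(CC=C(C)C)c(OCC=C)c(CC=C(C)C)c1 | intermediate
13 | mixed anhydride of acid 12 with trifluoroacetic acid | O=C(OC(=O)C(F)(F)F)/C=C(\Oc1cc(OCC=C)cc(OCC=C)c1CC=C(C)C)c1cc(CC=C(C)C)c(OCC=C)c(CC=C(C)C)c1 | intermediate
14 | 2-[3,5-bis(3-methylbut-2-en-1-yl)-4-(prop-2-en-1-yloxy)phenyl]-8-(3-methylbut-2-en-1-yl)-5,7-bis(prop-2-en-1-yloxy)-4H-chromen-4-one | CC(C)=CCc1cc(-c2cc(=O)c3c(OCC=C)cc(OCC=C)c(CC=C(C)C)c3o2)cc(CC=C(C)C)c1OCC=C | intermediate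
15 | epimedonin L, 5,7-dihydroxy-2-[4-hydroxy-3,5-bis(3-methylbut-2-en-1-yl)phenyl]-8-(3-methylbut-2-en-1-yl)-4H-chromen-4-one | CC(C)=CCc1cc(-c2cc(=O)c3c(O)cc(O)c(CC=C(C)C)c3o2)cc(CC=C(C)C)c1O | target

Total step count: 9. Longest linear sequence: 7 steps (steps 3 to 9, from 4-iodophenol); the ring A branch (steps 1 and 2) joins at step 6.

Steps most likely to fail:

1. Step 8 (key step). The trifluoroacetic acid set free may protonate prenyl double bonds, or trifluoroacetylation of the electron-rich ring A may overtake closure of the stabilised acyl group. The fallback sets out from 5 and 8 and comes back at 14; it gives up closure at carbon and builds an ynone that closes at oxygen without any acid. Phenol 5 would be ortho-formylated with MgCl2, Et3N and paraformaldehyde in MeCN, again at its only free ortho carbon, to 2-hydroxy-3-(3-methylbut-2-en-1-yl)-4,6-bis(prop-2-en-1-yloxy)benzaldehyde F1. Iodide 8 would be coupled with trimethylsilylacetylene (PdCl2(PPh3)2, CuI, Et3N) to {[3,5-bis(3-methylbut-2-en-1-yl)-4-(prop-2-en-1-yloxy)phenyl]ethynyl}trimethylsilane F2 and desilylated (K2CO3, MeOH) to 5-ethynyl-1,3-bis(3-methylbut-2-en-1-yl)-2-(prop-2-en-1-yloxy)benzene F3. The lithium acetylide of F3 (n-BuLi, THF, −78 °C, in excess to allow for the phenol) would add to F1 to give racemic 3-[3,5-bis(3-methylbut-2-en-1-yl)-4-(prop-2-en-1-yloxy)phenyl]-1-[2-hydroxy-3-(3-methylbut-2-en-1-yl)-4,6-bis(prop-2-en-1-yloxy)phenyl]prop-2-yn-1-ol F4. MnO2 in CH2Cl2 would oxidise F4 to 3-[3,5-bis(3-methylbut-2-en-1-yl)-4-(prop-2-en-1-yloxy)phenyl]-1-[2-hydroxy-3-(3-methylbut-2-en-1-yl)-4,6-bis(prop-2-en-1-yloxy)phenyl]prop-2-yn-1-one F5. Diethylamine in ethanol would then close F5 by 6-endo-dig oxa-Michael addition through its single free hydroxyl, the one beside the prenyl group, to flavone 14.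

2. Step 6. Conjugate addition of a hindered phenoxide to a donor-substituted ynoate may be slow, so that base-induced decomposition or drift of the double-bond geometry takes over. The fallback sets out from 5 and 8 and comes back at 12; it replaces the ynoate by a far more electrophilic ynal and reaches the acid by oxidation, not hydrolysis. Iodide 8 would be coupled with propargyl alcohol (PdCl2(PPh3)2, CuI, Et3N) to 3-[3,5-bis(3-methylbut-2-en-1-yl)-4-(prop-2-en-1-yloxy)phenyl]prop-2-yn-1-ol F6, which MnO2 would oxidise to 3-[3,5-bis(3-methylbut-2-en-1-yl)-4-(prop-2-en-1-yloxy)phenyl]prop-2-ynal F7. Phenol 5 would add to F7 (catalytic Et3N, MeCN, rt) to give (2Z)-3-[3,5-bis(3-methylbut-2-en-1-yl)-4-(prop-2-en-1-yloxy)phenyl]-3-[2-(3-methylbut-2-en-1-yl)-3,5-bis(prop-2-en-1-yloxy)phenoxy]prop-2-enal F8. Pinnick oxidation of F8 (NaClO2, NaH2PO4, excess 2-methylbut-2-ene, t-BuOH–H2O) would give acid 12.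

3. Step 2. Para-C-alkylation, O-alkylation and double alkylation of the very electron-rich phenoxide may erode the ortho regiochemistry on which the route depends. The fallback sets out from 3 and comes back at 5; it delivers the prenyl group by a sigmatropic shift that can only reach an ortho carbon. Phenol 3 would be alkylated with 3-chloro-3-methylbut-1-yne (CuCl2 catalyst, DBU, MeCN, 0 °C) to 1-[(2-methylbut-3-yn-2-yl)oxy]-3,5-bis(prop-2-en-1-yloxy)benzene F9. Semihydrogenation of F9 (H2, Pd/CaCO3 poisoned with Pb(OAc)2, quinoline) would give 1-[(2-methylbut-3-en-2-yl)oxy]-3,5-bis(prop-2-en-1-yloxy)benzene F10. Heating F10 in N,N-diethylaniline at about 120 °C would give 5 by aromatic Claisen rearrangement; the tertiary allyl ether should rearrange well below the temperature at which the two primary allyl ethers do.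

Further compounds
F1 | step 8 | 2-hydroxy-3-(3-methylbut-2-en-1-yl)-4,6-bis(prop-2-en-1-yloxy)benzaldehyde | O=Cc1c(OCC=C)cc(OCC=C)c(CC=C(C)C)c1O
F2 | step 8 | {[3,5-bis(3-methylbut-2-en-1-yl)-4-(prop-2-en-1-yloxy)phenyl]ethynyl}trimethylsilane | C[Si](C)(C)C#Cc1cc(CC=C(C)C)c(OCC=C)c(CC=C(C)C)c1
F3 | step 8 | 5-ethynyl-1,3-bis(3-methylbut-2-en-1-yl)-2-(prop-2-en-1-yloxy)benzene | C#Cc1cc(CC=C(C)C)c(OCC=C)c(CC=C(C)C)c1
F4 | step 8 | racemic 3-[3,5-bis(3-methylbut-2-en-1-yl)-4-(prop-2-en-1-yloxy)phenyl]-1-[2-hydroxy-3-(3-methylbut-2-en-1-yl)-4,6-bis(prop-2-en-1-yloxy)phenyl]prop-2-yn-1-ol | OC(C#Cc1cc(CC=C(C)C)c(OCC=C)c(CC=C(C)C)c1)c1c(OCC=C)cc(OCC=C)c(CC=C(C)C)c1O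
F5 | step 8 | 3-[3,5-bis(3-methylbut-2-en-1-yl)-4-(prop-2-en-1-yloxy)phenyl]-1-[2-hydroxy-3-(3-methylbut-2-en-1-yl)-4,6-bis(prop-2-en-1-yloxy)phenyl]prop-2-yn-1-one | O=C(C#Cc1cc(CC=C(C)C)c(OCC=C)c(CC=C(C)C)c1)c1c(OCC=C)cc(OCC=C)c(CC=C(C)C)c1O
F6 | step 6 | 3-[3,5-bis(3-methylbut-2-en-1-yl)-4-(prop-2-en-1-yloxy)phenyl]prop-2-yn-1-ol | OCC#Cc1cc(CC=C(C)C)c(OCC=C)c(CC=C(C)C)c1
F7 | step 6 | 3-[3,5-bis(3-methylbut-2-en-1-yl)-4-(prop-2-en-1-yloxy)phenyl]prop-2-ynal | O=CC#Cc1cc(CC=C(C)C)c(OCC=C)c(CC=C(C)C)c1
F8 | step 6 | (2Z)-3-[3,5-bis(3-methylbut-2-en-1-yl)-4-(prop-2-en-1-yloxy)phenyl]-3-[2-(3-methylbut-2-en-1-yl)-3,5-bis(prop-2-en-1-yloxy)phenoxy]prop-2-enal | O=C/C=C(\Oc1cc(OCC=C)cc(OCC=C)c1CC=C(C)C)c1cc(CC=C(C)C)c(OCC=C)c(CC=C(C)C)c1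
F9 | step 2 | 1-[(2-methylbut-3-yn-2-yl)oxy]-3,5-bis(prop-2-en-1-yloxy)benzene | C#CC(C)(C)Oc1cc(OCC=C)cc(OCC=C)c1
F10 | step 2 | 1-[(2-methylbut-3-en-2-yl)oxy]-3,5-bis(prop-2-en-1-yloxy)benzene | C=CC(C)(C)Oc1cc(OCC=C)cc(OCC=C)c1
A1 | direct plan | 1-[2-hydroxy-3-(3-methylbut-2-en-1-yl)-4,6-bis(prop-2-en-1-yloxy)phenyl]ethan-1-one | CC(=O)c1c(OCC=C)cc(OCC=C)c(CC=C(C)C)c1O
A2 | direct plan | 4-hydroxy-3,5-bis(3-methylbut-2-en-1-yl)benzaldehyde | CC(C)=CCc1cc(C=O)cc(CC=C(C)C)c1O
A3 | direct plan | (E)-1-[2-hydroxy-3-(3-methylbut-2-en-1-yl)-4,6-bis(prop-2-en-1-yloxy)phenyl]-3-[4-hydroxy-3,5-bis(3-methylbut-2-en-1-yl)phenyl]prop-2-en-1-one | CC(C)=CCc1cc(/C=C/C(=O)c2c(OCC=C)cc(OCC=C)c(CC=C(C)C)c2O)cc(CC=C(C)C)c1O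
A4 | direct plan | racemic 2-[4-hydroxy-3,5-bis(3-methylbut-2-en-1-yl)phenyl]-8-(3-methylbut-2-en-1-yl)-5,7-bis(prop-2-en-1-yloxy)chroman-4-one | CC(C)=CCc1cc(C2CC(=O)c3c(OCC=C)cc(OCC=C)c(CC=C(C)C)c3O2)cc(CC=C(C)C)c1O
A5 | direct plan | 2-[4-hydroxy-3,5-bis(3-methylbut-2-en-1-yl)phenyl]-8-(3-methylbut-2-en-1-yl)-5,7-bis(prop-2-en-1-yloxy)-4H-chromen-4-one | CC(C)=CCc1cc(-c2cc(=O)c3c(OCC=C)cc(OCC=C)c(CC=C(C)C)c3o2)cc(CC=C(C)C)c1O
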